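The numbers in the tables stem from a simulated flask on assumed constants; noise was put on by code.

The trap in a flask like autumn was to scale the electrophile lost with the nucleophile charged, and I nearly did that when you asked for a quick number and guessed that extra free base would help.

the same everywhere: electrophile 21 mM
- Saturday's: nucleophile 1.5 equiv; free base 3 equiv; run made earlier
- Thursday's: nucleophile 2 equiv; free base 3 equiv; run made earlier
- autumn: nucleophile 1.00 equiv; free base 3.00 equiv; time 8.0 d
- winter: nucleophile 1.00 equiv; free base 6.00 equiv; time 8.0 d
- dawn: nucleophile 1.00 equiv; free base 12.0 equiv; time 8.0 d

| run | time / d | electrophile / % | target / % |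
|---|---|---|---|
| Saturday's | 0.417 | 86.4 | 11.2 |
| Saturday's | 0.625 | 83.1 | 16.0 |
| Saturday's | 1.04 | 80.3 | 21.5 |
| Saturday's | 1.67 | 74.1 | 23.2 |
| Saturday's | 3.00 | 67.2 | 27.6 |
| Saturday's | 5.00 | 59.1 | 30.6 |
| Thursday's | 0.333 | 89.1 | 12.3 |
| Thursday's | 0.833 | 77.4 | 19.8 |
| Thursday's | 1.67 | 70.9 | 27.4 |
| Thursday's | 2.50 | 65.3 | 29.0 |
| Thursday's | 4.00 | 58.8 | 30.8 |
| Thursday's | 5.00 | 53.8 | 33.1 |

(scatter of a reading: 1 percentage point)

- percent here means electrophile units held: one side product counts as two
- steps that have been proposed: acid set free + free base <-> salt of the base; nucleophile -> decomposition product; electrophile + nucleophile -> acid set free + target; 2 nucleophile -> self-condensation product; electrophile + target -> side product; nucleophile + acid set free <-> protonated nucleophile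
- no earlier run changes the charge of free base; that part of a forecast is a guess

- part of the electrophile that has reacted at the end, autumn
- part of the electrophile that has reacted at the end, winter
- part of the electrophile that has reacted at the end, dawn
- what raising the equivalents of free base from its lowest to its highest value here does to the part of the electrophile that has reacted (changes below 5 percentage points count as none) (it falls / it rises / no change)

I began from the proposed step in which two nucleophile combine to the self-condensation product. If that step is what removes the nucleophile, c(nucleophile) decays with a lifetime inverse to its charge, so the time integral of c(nucleophile), which the electrophile feels, depends on charge and time through their product. Autumn's dose is 8.00 d, where the dose means the equivalents of nucleophile charged multiplied by the time.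

I tested this on the readings. Saturday's run at 5.00 d has a dose of 7.50 d and shows 40.9 % of the electrophile reacted, while Thursday's at 4.00 d has 8.00 d and shows 41.2 %, which agree within the scatter of 1 percentage point per reading. Thursday's dose there equals autumn's, so I committed to about 41.2 % for autumn. I held that as a low figure, since autumn runs twice as long and the electrophile + target step has more time.

Free base was a guess, as no run changes it. Acid set free, bound forms counted, cannot exceed the nucleophile charged, a third of autumn's free base, so my own reckoning kept autumn's number for winter and dawn.

The forecast differed from my level figure: it stood at 41 %, 43 % and 44 %, trend no change, expecting “a small rise, under 5 points”.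

The flasks give 43.0 %, 43.3 % and 43.0 %, a change of 0.033 points, so no change.

    acid set free + free base ⇌ salt of the base (K = 13000 /M, k = 0.00320 /M/s)
    nucleophile → decomposition product (k = 2.20 × 10⁻⁹ /s)
    electrophile + nucleophile → acid set free + target (k = 1.70 × 10⁻⁴ /M/s)
    2 nucleophile → self-condensation product (k = 3.60 × 10⁻⁴ /M/s)
    electrophile + target → side product (k = 4.20 × 10⁻⁵ /M/s)
    nucleophile + acid set free ⇌ protonated nucleophile, settled at all times (K = 6400 /M)

In autumn, at a dose of 8.00 d, the nucleophile, the limiting reagent, ends at 5.8 % of its charge, less than the electrophile's 57 %. The neighbouring flask, autumn with 0.600 equiv of nucleophile, has a dose of 4.80 d. That lies between Saturday's 4.50 d at 3.00 d and Thursday's 5.00 d at 2.50 d, whose readings show 32.8 % and 34.7 % of the electrophile reacted. The neighbouring flask gives 33.9 %.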